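Assumption: the SMILES encodes (2S)-kazinol B, with C2 of the flavan as the only stereocentre. The route is planned for 2S.

## Retrosynthetic overview
1. Kazinol B ⇐ desilylation ⇐ aromatic Claisen rearrangement of a (2S)-flavan carrying a 3′-O-(1,1-dimethylallyl) ether. This ether serves as both the phenol protection and the latent 2′-prenyl group.
2. Flavan O1–C2 bond ⇐ intramolecular Mitsunobu (inversion) of an (R)-1,3-diarylpropan-1-ol ⇐ ketoreductase (KRED) reduction of the achiral ketone, which sets the only stereocentre.
3. Ketone C2–C1′ bond ⇐ chromenyl-lithium plus a Weinreb amide made by opening 7-silyloxy-dihydrocoumarin (from umbelliferone).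
4. Bromochromenol ⇐ 5-bromosalicylaldehyde by O-(1,1-dimethylpropargyl)ation, Baeyer–Villiger (CHO → OH), and propargyl Claisen/electrocyclisation.
5. Ring order: both benzene rings are bought. The dimethylpyran ring forms first (step 4). The coumarin lactone is opened (step 9) and re-closed as the flavan dihydropyran last (step 12).

## Route

**Step 1**
Reactants: 1, 5-bromo-2-hydroxybenzaldehyde; 2, 3-chloro-3-methylbut-1-yne
Product: 3, 5-bromo-2-[(2-methylbut-3-yn-2-yl)oxy]benzaldehyde
Conditions: 2 (1.5 equiv), DBU, CuCl2·2H2O (1 mol %), MeCN, 0 °C → rt, N2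
Reagents that add atoms: 2, 3-chloro-3-methylbut-1-yne, C#CC(C)(C)Cl
Why: Cu-catalysed O-propargylation with a tertiary propargylic chloride works well on acidic, electron-poor phenols, and the single OH (para to Br) fixes the future pyran oxygen unambiguously.

**Step 2**
Reactants: 3
Product: 4, 5-bromo-2-[(2-methylbut-3-yn-2-yl)oxy]phenyl formate
Conditions: mCPBA (1.5 equiv), NaHCO3, CH2Cl2, rt
Reagents that add atoms: mCPBA, O=C(OO)c1cccc(Cl)c1 (one O)
Why: Baeyer–Villiger oxidation of an o-alkoxybenzaldehyde proceeds by aryl migration to the formate, and the terminal alkyne and aryl bromide are inert to the peracid.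

**Step 3**
Reactants: 4
Product: 5, 5-bromo-2-[(2-methylbut-3-yn-2-yl)oxy]phenol
Conditions: K2CO3, MeOH, 0 °C → rt
Reagents that add atoms: none
Why: Mild methanolysis of the aryl formate releases the second, now differentiated, catechol oxygen without touching the tertiary ether.

**Step 4**
Reactants: 5
Product: 6, 6-bromo-2,2-dimethyl-2H-chromen-8-ol
Conditions: PhNEt2, 180 °C, 2 h, Ar
Reagents that add atoms: none
Why: The propargyl Claisen rearrangement, 1,5-H shift and oxa-6π electrocyclisation can only end at the one H-bearing ortho carbon, which gives the 6-bromo-8-hydroxy pattern.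

**Step 5**
Reactants: 6; 2, 3-chloro-3-methylbut-1-yne
Product: 7, 6-bromo-2,2-dimethyl-8-[(2-methylbut-3-yn-2-yl)oxy]-2H-chromene
Conditions: 2 (1.5 equiv), DBU, CuCl2·2H2O (1 mol %), MeCN, 0 °C → rt
Reagents that add atoms: 2, 3-chloro-3-methylbut-1-yne, C#CC(C)(C)Cl
Why: This is the same Cu-catalysed tertiary O-propargylation as step 1, run far below the rearrangement temperature on the only free OH.

**Step 6**
Reactants: 7
Product: 8, 6-bromo-2,2-dimethyl-8-[(2-methylbut-3-en-2-yl)oxy]-2H-chromene
Conditions: H2 (1 atm), Lindlar catalyst, quinoline, EtOAc, rt, stopped at 1 equiv H2; Et3N-deactivated silica, kept below 40 °C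
Reagents that add atoms: none
Why: Lindlar semihydrogenation reduces the terminal alkyne much faster than the disubstituted chromene alkene or the C–Br bond, giving the 1,1-dimethylallyl ether.

**Step 7**
Reactants: 9, umbelliferone (7-hydroxy-2H-chromen-2-one)
Product: 10, 7-hydroxychroman-2-one
Conditions: H2 (3 bar), 10 % Pd/C, AcOH, 50 °C
Reagents that add atoms: none
Why: Catalytic hydrogenation saturates the coumarin C3=C4 bond before any sensitive alkene is present, so no chemoselective enone reduction is needed later.

**Step 8**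
Reactants: 10
Product: 11, 7-[(triisopropylsilyl)oxy]chroman-2-one
Conditions: TIPSOTf, 2,6-lutidine, CH2Cl2, 0 °C
Reagents that add atoms: TIPSOTf, CC(C)[Si](C(C)C)(C(C)C)OS(=O)(=O)C(F)(F)F
Why: Phenol silylation with a non-nucleophilic base leaves the reactive aryl lactone closed, and TIPS is removable at the end without acid or hydrogen.

**Step 9**
Reactants: 11
Product: 12, 3-{2-hydroxy-4-[(triisopropylsilyl)oxy]phenyl}-N-methoxy-N-methylpropanamide
Conditions: MeNH(OMe)·HCl, AlMe3, CH2Cl2, 0 °C → rt; Rochelle-salt work-up
Reagents that add atoms: N,O-dimethylhydroxylamine hydrochloride, CNOC.Cl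
Why: Weinreb aminolysis of the strained aryl lactone is fast and effectively irreversible, and it frees exactly the phenol that will later become O1 of the flavan.

**Step 10**
Reactants: 8; 12
Product: 13, 1-{2,2-dimethyl-8-[(2-methylbut-3-en-2-yl)oxy]-2H-chromen-6-yl}-3-{2-hydroxy-4-[(triisopropylsilyl)oxy]phenyl}propan-1-one
Conditions: 8 (1.2 equiv), n-BuLi, THF, −78 °C; add to 12 pre-deprotonated with NaH (THF, 0 °C → −78 °C); −78 → −20 °C; aq NH4Cl
Reagents that add atoms: none beyond reactants 8 and 12
Why: Br/Li exchange followed by Weinreb ketone synthesis stops at the ketone through the stable chelated tetrahedral intermediate, and the phenoxide needs no protecting group because the ether carbon of 8 bears no α-H to deprotonate.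

**Step 11 (key step)**
Reactants: 13
Product: 14, (1R)-1-{2,2-dimethyl-8-[(2-methylbut-3-en-2-yl)oxy]-2H-chromen-6-yl}-3-{2-hydroxy-4-[(triisopropylsilyl)oxy]phenyl}propan-1-ol
Conditions: (R)-selective ketoreductase (KRED, NADPH-dependent short-chain dehydrogenase/reductase, chosen from an engineered panel), NADP+ (cat.), i-PrOH/0.1 M K-phosphate pH 7.0 (1:1), 5 % DMSO, 1 mM MgSO4, 35 °C, 24–48 h, N2 sweep to remove acetone; ee checked by chiral HPLC
Reagents that add atoms: none
Why: In this biocatalytic asymmetric ketone reduction the KRED delivers hydride from NADPH (recycled by i-PrOH) to the Si face to set the (R)-carbinol, and 1,3-diarylpropan-1-ones without an ortho substituent on the aroyl ring are an established bulky–bulky KRED substrate class.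

**Step 12**
Reactants: 14
Product: 15, (2S)-2-{2,2-dimethyl-8-[(2-methylbut-3-en-2-yl)oxy]-2H-chromen-6-yl}-7-[(triisopropylsilyl)oxy]chromane
Conditions: PPh3, DIAD (slow addition), toluene (0.02 M), −10 → 0 °C
Reagents that add atoms: none
Why: In the intramolecular Mitsunobu etherification the phenol displaces the oxyphosphonium by SN2 with inversion (1R → 2S), and the cold, non-polar, dilute medium suppresses ionisation of the p-alkoxybenzylic centre.

**Step 13**
Reactants: 15
Product: 16, 2,2-dimethyl-7-(3-methylbut-2-en-1-yl)-6-{(2S)-7-[(triisopropylsilyl)oxy]chroman-2-yl}-2H-chromen-8-ol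
Conditions: PhNEt2, 130 °C, 2–4 h, Ar, base-washed glassware; direct chromatography
Reagents that add atoms: none
Why: The aromatic Claisen [3,3] rearrangement transposes the tertiary allyl ether to the only H-bearing ortho carbon (C7 = C2′) as a linear prenyl group and frees the 8-OH, while the neutral/basic medium leaves C2 untouched.

**Step 14**
Reactants: 16
Product: 17, kazinol B, 6-[(2S)-7-hydroxychroman-2-yl]-2,2-dimethyl-7-(3-methylbut-2-en-1-yl)-2H-chromen-8-ol
Conditions: TBAF, AcOH (1:1), THF, 0 °C
Reagents that add atoms: none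
Why: Buffered fluoride desilylation of the aryl TIPS ether avoids acid, which would cyclise the o-prenylphenol or ionise C2, and avoids hydrogen, which would reduce the alkenes.

## Compound list
| No. | Name | SMILES | Role |
|---|---|---|---|
| 1 | 5-bromo-2-hydroxybenzaldehyde | O=Cc1cc(Br)ccc1O | starting material |
| 2 | 3-chloro-3-methylbut-1-yne | C#CC(C)(C)Cl | starting material |
| 3 | 5-bromo-2-[(2-methylbut-3-yn-2-yl)oxy]benzaldehyde | O=Cc1cc(Br)ccc1OC(C)(C)C#C | intermediate |
| 4 | 5-bromo-2-[(2-methylbut-3-yn-2-yl)oxy]phenyl formate | O=COc1cc(Br)ccc1OC(C)(C)C#C | intermediate |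
| 5 | 5-bromo-2-[(2-methylbut-3-yn-2-yl)oxy]phenol | Oc1cc(Br)ccc1OC(C)(C)C#C | intermediate |
| 6 | 6-bromo-2,2-dimethyl-2H-chromen-8-ol | CC1(C)C=Cc2cc(Br)cc(O)c2O1 | intermediate |
| 7 | 6-bromo-2,2-dimethyl-8-[(2-methylbut-3-yn-2-yl)oxy]-2H-chromene | CC1(C)C=Cc2cc(Br)cc(OC(C)(C)C#C)c2O1 | intermediate |
| 8 | 6-bromo-2,2-dimethyl-8-[(2-methylbut-3-en-2-yl)oxy]-2H-chromene | CC1(C)C=Cc2cc(Br)cc(OC(C)(C)C=C)c2O1 | intermediate |
| 9 | umbelliferone | O=c1ccc2ccc(O)cc2o1 | starting material |
| 10 | 7-hydroxychroman-2-one | O=C1CCc2ccc(O)cc2O1 | intermediate |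
| 11 | 7-[(triisopropylsilyl)oxy]chroman-2-one | O=C1CCc2ccc(O[Si](C(C)C)(C(C)C)C(C)C)cc2O1 | intermediate |
| 12 | 3-{2-hydroxy-4-[(triisopropylsilyl)oxy]phenyl}-N-methoxy-N-methylpropanamide | CON(C)C(=O)CCc1ccc(O[Si](C(C)C)(C(C)C)C(C)C)cc1O | intermediate |
| 13 | diarylpropanone (achiral) | O=C(CCc1ccc(O[Si](C(C)C)(C(C)C)C(C)C)cc1O)c1cc2c(c(OC(C)(C)C=C)c1)OC(C)(C)C=C2 | intermediate |
| 14 | (1R)-diarylpropanol | O[C@H](CCc1ccc(O[Si](C(C)C)(C(C)C)C(C)C)cc1O)c1cc2c(c(OC(C)(C)C=C)c1)OC(C)(C)C=C2 | intermediate |
| 15 | (2S)-flavan, 3′-O-(1,1-dimethylallyl), 7-OTIPS | C=CC(C)(C)Oc1cc([C@@H]2CCc3ccc(O[Si](C(C)C)(C(C)C)C(C)C)cc3O2)cc2c1OC(C)(C)C=C2 | intermediate |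
| 16 | (2S)-7-O-TIPS-kazinol B | CC(C)=CCc1c([C@@H]2CCc3ccc(O[Si](C(C)C)(C(C)C)C(C)C)cc3O2)cc2c(c1O)OC(C)(C)C=C2 | intermediate |
| 17 | kazinol B (2S) | CC(C)=CCc1c([C@@H]2CCc3ccc(O)cc3O2)cc2c(c1O)OC(C)(C)C=C2 | target |

## Summary
Total steps: 14. Longest linear sequence: 11 (steps 1–6, then 10–14). The umbelliferone branch (steps 7–9) joins at step 10.

**Steps most likely to fail**
1. **Step 11, KRED reduction.** The ketone is large and very lipophilic, so conversion or ee may be too low.
   - Fallback: move the enzymatic reduction to a small ketone.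
   - Add the aryllithium from 8 to 3-chloro-N-methoxy-N-methylpropanamide and KRED-reduce the resulting β-chloropropiophenone-type ketone to the (R)-chloro alcohol.
   - Couple this with 2-iodo-5-(TIPSO)phenol by intermolecular Mitsunobu (inversion).
   - After Cl → I exchange, close the C ring by I/Li exchange and intramolecular alkylation (Parham cyclisation).
2. **Step 12, Mitsunobu cyclisation.** Partial SN1 ionisation at the p-alkoxybenzylic carbon could erode ee, and elimination to the styrene is also possible.
   - Fallback: never break the carbinol C–O bond.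
   - Build the A-ring fragment with Br in place of the 2-OH and reduce with the enantiocomplementary (S)-selective KRED.
   - Close the ring by Pd-catalysed intramolecular aryl C–O coupling, which proceeds with retention.
3. **Step 13, late Claisen rearrangement.** The migration terminus is crowded, and loss of isoprene or para migration may compete.
   - Fallback: run the Claisen on the achiral bromide 8 to give 6-bromo-7-prenyl-chromen-8-ol and silylate the phenol.
   - Carry the prenyl group through the coupling, KRED reduction and Mitsunobu steps, and finish with a global fluoride desilylation.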